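# Total synthesis of ubiquinol-6 (17) by building the arene last from a squarate and a 2-alkyne

## Analysis of the target

- Ubiquinol-6 (17) is a hexasubstituted benzene. C1 and C4 carry OH, C2 and C3 carry OMe, C5 carries CH3, and C6 carries an all-E hexaprenyl chain (backbone C1'–C24', 30 carbons).
- The molecule has no stereocentre and is achiral. All stereochemical information lies in the five trisubstituted E olefins Δ2', Δ6', Δ10', Δ14' and Δ18'. The sixth olefin, Δ22', is an isopropylidene.
- These olefins are insulated from each other by CH2CH2 links. No olefin can control another, so each must be bought or set on its own and then left untouched.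
- The hydroquinone is oxidised by air to the quinone.
- Acid adds the C1 hydroxyl to Δ2' (chromanol closure), scrambles Δ2' through an allyl cation, and starts cation–olefin cyclisation along the chain.
- The hard points are threefold:
  - joining ring and chain at C6–C1' without an allyl cation;
  - building a C30 chain from C15 material without loss of geometry;
  - arriving at the hydroquinone level under neutral, non-oxidising conditions.
- The feature that invites the strategy is the ring edge C1(OH)–C2(OMe)–C3(OMe)–C4(OH). These four contiguous carbons with four oxygens have the connectivity of a squaric acid diester and are locally mirror-symmetric.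
- The remaining edge C5=C6, with CH3 on C5 and C1'H2 on C6, is a reduced 2-alkyne. Because the mirror plane exchanges C5 and C6, either orientation of the union gives the same compound.

## Retrosynthetic reasoning

**17 ⇒ 14.** The last disconnection is the benzene ring itself.
- The C1–C6 bond is cut and C1 is rejoined to C4. This passes back through dienone 16 and dienylketene 15 to the 4-alkenyl-4-hydroxycyclobutenone 14, an isomer of 17.
- The forward reaction needs only heat, so the acid- and air-sensitive target appears in a reagent-free step and already at the hydroquinone level.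
- It has to open the four-membered ring with the alkenyl group turned inward, close the six-membered ring, and aromatise.

**14 ⇒ 12 + 13, and 13 ⇒ 11 ⇒ 9.**
- Cutting C4–C5 separates the whole oxygenated edge as dimethyl squarate 12 from the alkenyllithium 13. Compound 13 comes from iodide 11 by exchange, and 11 comes from the 2-alkyne 9 by hydrozirconation and iodination.
- Taken together, the two ring bonds C4–C5 and C1–C6 are cut. The target thus falls into a C6 building block that is bought and a hydrocarbon.
- Since 12 is symmetric, the regiochemistry of the hydrometalation of 9 has no consequence for 17. This removes the usual weakness of unsymmetrical dialkylalkynes.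

**9 ⇒ 8 ⇒ 5 + 6 (as its anion 7).**
- The chain is cut at C12'–C13', its exact midpoint, into two C15 halves.
- This CH2–CH2 bond lies between two allyl positions. The forward reaction joins an allyl anion stabilised by a phenylsulfonyl group (7) to an allylic bromide (5). The sulfonyl group of 8 is then replaced by hydride under palladium catalysis.
- No olefin takes part in bond formation, so four bought E olefins are carried through unchanged.

**5 ⇒ 4 ⇒ 3.**
- The bromide goes back to the allylic alcohol 4, and 4 goes back to the hydrocarbon 3 by selenium-mediated allylic oxidation of the E methyl group of the isopropylidene terminus.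
- This step turns the isopropylidene of the proximal half into the fifth E olefin (Δ10').
- The 2-butynyl end of 3 is inert to all chain chemistry, so no protecting group is needed anywhere.

**3 ⇒ 1 + 2, and 6 ⇒ 1.**
- The C6–C1' bond is the bond of the textbook route. Here it is made first, as an sp–sp3 coupling of propynyl Grignard 2 with farnesyl bromide 1, with no arene and no cation involved.
- The sulfone 6 comes from the same bromide 1. Both halves of the chain therefore come from one commercial C15 compound.

## Alternatives that were turned down

**Alternative 1:** the textbook cut at C6–C1'. The forward step is a Lewis-acid-mediated Friedel–Crafts allylation of 2,3-dimethoxy-5-methylhydroquinone A1 with all-E-hexaprenol A2.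
- Ionisation of A2 gives a delocalised allyl cation. It can lose the Δ2' geometry, react at C3', alkylate oxygen, or be captured by Δ6'.
- The same acid then closes the C1 hydroxyl of the product onto Δ2'.
- A2 is not commercial and needs the same C15 + C15 union. It also needs a protecting group on its allylic oxygen, and such a group is itself at risk under the palladium/hydride desulfonylation.
- The least selective step would stand last, on the most valuable material.

**Alternative 2:** a cut at C1'–C2'. The forward step is a nickel(0)-catalysed coupling of 2-(chloromethyl)-5,6-dimethoxy-3-methyl-1,4-benzoquinone A3 with the E-alkenylalane A4. A4 is made by zirconium-catalysed carboalumination of the terminal alkyne A5.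
- The geometry at Δ2' would be secure.
- However, A5 contains a C25 segment that does not divide into two C15 units. It needs an ω-functionalised and protected C10 piece, then deprotection, halogenation and propargylation.
- A3 takes several steps of its own.
- The coupling ends at the quinone level, so a reduction still follows.
- The ring is bought ready-made, and the step builds only one bond next to it.

**Alternative 3:** another de novo arene, a Dötz benzannulation of alkyne 9 with pentacarbonyl[(1,2-dimethoxyethenyl)(methoxy)carbene]chromium A6 and CO.
- The carbene carbon ends para to the new phenol, so the product is the O-methyl ether A7 and not 17.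
- The extra methyl group must be removed by oxidative demethylation in the presence of six electron-rich olefins, followed by a reduction.
- A6 is a heavily donor-substituted, poorly accessible carbene complex that is used in stoichiometric amount.
- The ring of A7 is no longer symmetric, so the poor regioselectivity of a dialkylalkyne reappears until the oxidation.

Key step: step 9

Assumption: 17 has no stereocentre, so "single enantiomer" is read as the single all-E geometrical isomer. Compound 1 is taken as the commercial (2E,6E) grade.

## Route

Step 1
Reactants: 1 (2E,6E)-farnesyl bromide; 2 1-propynylmagnesium bromide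
Product: 3 (5E,9E)-6,10,14-trimethylpentadeca-5,9,13-trien-2-yne
Conditions: CuI (10 mol %), THF, 0 °C to rt
Reagents that add atoms: none
Why: Copper(I)-catalysed coupling of an alkynyl Grignard reagent with an allylic bromide (skipped-enyne synthesis); attack should occur at the primary carbon because the γ-carbon is fully substituted, and the olefins are not involved, so both E geometries are kept.

Step 2
Reactants: 3 (5E,9E)-6,10,14-trimethylpentadeca-5,9,13-trien-2-yne
Product: 4 (2E,6E,10E)-2,6,10-trimethylpentadeca-2,6,10-trien-13-yn-1-ol
Conditions: SeO2 (0.3 equiv), t-BuOOH (2 equiv), salicylic acid (0.1 equiv), CH2Cl2, 0 °C to rt, stopped at partial conversion, 3 recovered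
Reagents that add atoms: tert-butyl hydroperoxide, CC(C)(C)OO (oxygen atom, passed on by catalytic SeO2, O=[Se]=O)
Why: Riley-type allylic oxidation in its catalytic form: ene reaction at the least hindered olefin, the isopropylidene, then a [2,3]-sigmatropic shift whose envelope transition state delivers oxygen to the E methyl group and thereby sets the future Δ10' olefin as E. The alkyne is much less reactive than a trisubstituted olefin towards selenium(IV).

Step 3
Reactants: 4 (2E,6E,10E)-2,6,10-trimethylpentadeca-2,6,10-trien-13-yn-1-ol
Product: 5 (2E,6E,10E)-1-bromo-2,6,10-trimethylpentadeca-2,6,10-trien-13-yne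
Conditions: CBr4, PPh3, CH2Cl2, 0 °C
Reagents that add atoms: carbon tetrabromide, BrC(Br)(Br)Br
Why: Appel reaction; the neutral SN2 displacement at a primary allylic carbon should proceed without allylic shift or E/Z change, and olefins and alkyne are inert.

Step 4
Reactants: 1 (2E,6E)-farnesyl bromide
Product: 6 (2E,6E)-farnesyl phenyl sulfone
Conditions: PhSO2Na, DMF, rt
Reagents that add atoms: sodium benzenesulfinate, [Na+].[O-]S(=O)c1ccccc1
Why: S-alkylation of a sulfinate by a primary allylic bromide (SN2), which leaves the olefin geometry untouched.

Step 5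
Reactants: 6 (2E,6E)-farnesyl phenyl sulfone; 5 (2E,6E,10E)-1-bromo-2,6,10-trimethylpentadeca-2,6,10-trien-13-yne
Product: 8 (5E,9E,13E,17E,21E)-6,10,14,18,22,26-hexamethyl-16-(phenylsulfonyl)heptacosa-5,9,13,17,21,25-hexaen-2-yne (racemic), via lithiated sulfone 7 (not isolated)
Conditions: n-BuLi (1.05 equiv), THF–DMPU, −78 °C; then 5, −78 to −20 °C
Reagents that add atoms: none
Why: Biellmann-type alkylation of an α-lithiated allyl sulfone, which reacts at its α-carbon with the primary allylic bromide and forms C12'–C13'. The anion is too weak a base to deprotonate the doubly activated CH2 next to the alkyne, and the new stereocentre is removed in step 6.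

Step 6
Reactants: 8 (5E,9E,13E,17E,21E)-6,10,14,18,22,26-hexamethyl-16-(phenylsulfonyl)heptacosa-5,9,13,17,21,25-hexaen-2-yne (racemic)
Product: 9 (5E,9E,13E,17E,21E)-6,10,14,18,22,26-hexamethylheptacosa-5,9,13,17,21,25-hexaen-2-yne
Conditions: PdCl2(dppp) (5 mol %), LiHBEt3 (2.2 equiv), THF, 0 °C
Reagents that add atoms: none
Why: Palladium-catalysed hydride desulfonylation of an allyl sulfone: ionisation to a π-allylpalladium species, hydride transfer to the metal and reductive elimination at the carbon that carried sulfur, which with the chelating diphosphine should keep position and E geometry of Δ14'. Isolated olefins and the dialkylalkyne are not reduced by the borohydride at 0 °C.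

Step 7
Reactants: 9 (5E,9E,13E,17E,21E)-6,10,14,18,22,26-hexamethylheptacosa-5,9,13,17,21,25-hexaen-2-yne
Product: 11 (2E,5E,9E,13E,17E,21E)-2-iodo-6,10,14,18,22,26-hexamethylheptacosa-2,5,9,13,17,21,25-heptaene, via alkenylzirconocene 10 (not isolated)
Conditions: Cp2Zr(H)Cl (1.5 equiv), THF, rt, dark; then I2, THF, −78 to 0 °C
Reagents that add atoms: iodine, II
Why: Hydrozirconation with the Schwartz reagent is a syn addition that is selective for the alkyne over trisubstituted olefins and, with a slight excess of reagent, places zirconium next to the methyl group; iodinolysis proceeds with retention and gives the E iodide. Any share of the opposite regiochemistry need not be separated, because steps 8 and 9 would carry it to the same 17.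

Step 8
Reactants: 11 (2E,5E,9E,13E,17E,21E)-2-iodo-6,10,14,18,22,26-hexamethylheptacosa-2,5,9,13,17,21,25-heptaene; 12 dimethyl squarate (3,4-dimethoxycyclobut-3-ene-1,2-dione)
Product: 14 4-hydroxy-2,3-dimethoxy-4-[(2E,5E,9E,13E,17E,21E)-6,10,14,18,22,26-hexamethylheptacosa-2,5,9,13,17,21,25-heptaen-2-yl]cyclobut-2-en-1-one (racemic), via alkenyllithium 13 (not isolated)
Conditions: t-BuLi (2.05 equiv), Et2O, −78 °C; cannulated into 12 (1.2 equiv), THF, −78 °C; aq. NH4Cl at −78 °C; short pad of Et3N-deactivated silica
Reagents that add atoms: none
Why: Iodine–lithium exchange with retention of geometry is much faster at −78 °C than deprotonation of the doubly allylic CH2, and alkenyllithiums add 1,2 to one carbonyl group of squarate diesters. Inverse addition suppresses a second addition, and the racemic carbinol centre is erased in step 9.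

Step 9
Reactants: 14 4-hydroxy-2,3-dimethoxy-4-[(2E,5E,9E,13E,17E,21E)-6,10,14,18,22,26-hexamethylheptacosa-2,5,9,13,17,21,25-heptaen-2-yl]cyclobut-2-en-1-one (racemic)
Product: 17 ubiquinol-6, via dienylketene 15 (not isolated), via cyclohexadienone 16 (not isolated)
Conditions: degassed p-xylene (0.01 M), base-washed glassware, Ar, reflux (138 °C); isolation under Ar
Reagents that add atoms: none
Why: Moore–Liebeskind ring expansion of a 4-alkenyl-4-hydroxycyclobutenone, a reaction type with close precedent for adducts of dimethyl squarate with 2-alkenyllithiums. Heat opens the strained ring by conrotatory 4π electrocyclic cleavage of the bond between the carbonyl carbon and the carbinol carbon; the donor OH rotates outward (torquoselectivity), so the alkenyl group turns inward and stands cis to the ketene in 15. The six-membered ring is closed by a thermal disrotatory 6π electrocyclisation that joins the ketene carbon (future C1) to the alkene CH (future C6), whose chain points outward thanks to the E geometry set in step 7. Dienone 16 holds the only new sp3 centre (C6), which is erased at once by enolisation to the arene, so no stereocentre has to be controlled and the racemic centre of 14 disappears as well. The step needs chemoselectivity over six isolated olefins and the doubly allylic C1'H2: no acid, base, metal or oxidant is present, the intramolecular 6π closure should outrun any [2+2] addition of the ketene to the remote unactivated olefins, and Δ2' never becomes part of a cation, so its E geometry is kept. Regiochemistry cannot fail, because the edge C1–C4 is symmetric and either orientation of the alkenyl unit gives 17. The product is an isomer of 14 and appears directly at the hydroquinone level, provided that oxygen is excluded.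

## Compound list

1 | (2E,6E)-farnesyl bromide | BrC/C=C(\C)CC/C=C(\C)CCC=C(C)C | starting material
2 | 1-propynylmagnesium bromide | CC#C[Mg]Br | starting material
3 | (5E,9E)-6,10,14-trimethylpentadeca-5,9,13-trien-2-yne | CC#CC/C=C(\C)CC/C=C(\C)CCC=C(C)C | intermediate
4 | (2E,6E,10E)-2,6,10-trimethylpentadeca-2,6,10-trien-13-yn-1-ol | CC#CC/C=C(\C)CC/C=C(\C)CC/C=C(\C)CO | intermediate
5 | (2E,6E,10E)-1-bromo-2,6,10-trimethylpentadeca-2,6,10-trien-13-yne | CC#CC/C=C(\C)CC/C=C(\C)CC/C=C(\C)CBr | intermediate
6 | (2E,6E)-farnesyl phenyl sulfone | O=S(=O)(C/C=C(\C)CC/C=C(\C)CCC=C(C)C)c1ccccc1 | intermediate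
7 | α-lithiated (2E,6E)-farnesyl phenyl sulfone | [Li]C(/C=C(\C)CC/C=C(\C)CCC=C(C)C)S(=O)(=O)c1ccccc1 | intermediate
8 | (5E,9E,13E,17E,21E)-6,10,14,18,22,26-hexamethyl-16-(phenylsulfonyl)heptacosa-5,9,13,17,21,25-hexaen-2-yne (racemic) | CC#CC/C=C(\C)CC/C=C(\C)CC/C=C(\C)CC(/C=C(\C)CC/C=C(\C)CCC=C(C)C)S(=O)(=O)c1ccccc1 | intermediate
9 | (5E,9E,13E,17E,21E)-6,10,14,18,22,26-hexamethylheptacosa-5,9,13,17,21,25-hexaen-2-yne | CC#CC/C=C(\C)CC/C=C(\C)CC/C=C(\C)CC/C=C(\C)CC/C=C(\C)CCC=C(C)C | intermediate
10 | (E)-alkenylzirconocene chloride from 9, Zr at C2 (Cp drawn σ-bonded) | C/C([Zr](Cl)(C1C=CC=C1)C1C=CC=C1)=C\C/C=C(\C)CC/C=C(\C)CC/C=C(\C)CC/C=C(\C)CC/C=C(\C)CCC=C(C)C | intermediate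
11 | (2E,5E,9E,13E,17E,21E)-2-iodo-6,10,14,18,22,26-hexamethylheptacosa-2,5,9,13,17,21,25-heptaene | C/C(I)=C\C/C=C(\C)CC/C=C(\C)CC/C=C(\C)CC/C=C(\C)CC/C=C(\C)CCC=C(C)C | intermediate
12 | dimethyl squarate (3,4-dimethoxycyclobut-3-ene-1,2-dione) | COC1=C(OC)C(=O)C1=O | starting material
13 | (E)-alkenyllithium from 11 | C/C([Li])=C\C/C=C(\C)CC/C=C(\C)CC/C=C(\C)CC/C=C(\C)CC/C=C(\C)CCC=C(C)C | intermediate
14 | 4-hydroxy-2,3-dimethoxy-4-[(2E,5E,9E,13E,17E,21E)-6,10,14,18,22,26-hexamethylheptacosa-2,5,9,13,17,21,25-heptaen-2-yl]cyclobut-2-en-1-one (racemic) | COC1=C(OC)C(O)(/C(C)=C/C/C=C(\C)CC/C=C(\C)CC/C=C(\C)CC/C=C(\C)CC/C=C(\C)CCC=C(C)C)C1=O | intermediate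
15 | dienylketene from 14 (alkenyl group cis to the ketene) | O=C=C(OC)/C(OC)=C(/O)\C(C)=C\C/C=C(\C)CC/C=C(\C)CC/C=C(\C)CC/C=C(\C)CC/C=C(\C)CCC=C(C)C | intermediate
16 | 4-hydroxy-2,3-dimethoxy-5-methyl-6-[(all-E)-hexaprenyl]cyclohexa-2,4-dien-1-one | COC1=C(OC)C(=O)C(C/C=C(\C)CC/C=C(\C)CC/C=C(\C)CC/C=C(\C)CC/C=C(\C)CCC=C(C)C)C(C)=C1O | intermediate
17 | ubiquinol-6 | COc1c(O)c(C)c(C/C=C(\C)CC/C=C(\C)CC/C=C(\C)CC/C=C(\C)CC/C=C(\C)CCC=C(C)C)c(O)c1OC | target

## Step count and least certain steps

- Total step count: 9.
- Longest linear sequence: 8 (steps 1, 2, 3, 5, 6, 7, 8, 9).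
- No protecting group is used.

**Step 9 (key step).**
- What may go wrong:
  - The dienylketene may be diverted before ring closure, by addition of a hydroxyl group of substrate or product, which becomes more likely at high concentration.
  - The product may be oxidised by air during isolation.
  - Traces of acid on glass or silica may close the C1 hydroxyl onto Δ2'.
- Fallback: it sets out from 9 and 12, skips steps 7 and 8, and comes back at 17.
  - Chlorotris(triphenylphosphine)cobalt(I) inserts into the bond between the two carbonyl carbons of 12. This gives chloro(2,3-dimethoxymaleoyl)bis(triphenylphosphine)cobalt(III) F1.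
  - On thermal or Lewis-acid activation, F1 takes up alkyne 9 by insertion and reductive elimination (maleoylcobalt quinone synthesis). The product is ubiquinone-6 F2, again with no regiochemical question.
  - F2 is stable to air and chromatography. It is reduced with aqueous Na2S2O4 in a two-phase system under argon to 17.
  - Precedent is less close for a dialkoxy-substituted dione than for alkyl- or monoalkoxy-substituted ones.

**Step 2.**
- What may go wrong:
  - Site selectivity may be poor, with attack at the allylic CH2 groups of the two internal olefins, which are not deactivated here.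
  - The methylene between alkyne and Δ5 may be oxidised slowly.
  - Over-oxidation to the aldehyde level may occur; a borohydride treatment of the crude product would reverse it.
- Fallback: it sets out from 3 and comes back at 8.
  - Terminal-selective bromohydrin formation (NBS, aqueous THF) gives (6E,10E)-3-bromo-2,6,10-trimethylpentadeca-6,10-dien-13-yn-2-ol F3.
  - K2CO3 in MeOH closes it to 2,2-dimethyl-3-[(3E,7E)-3,7-dimethyldodeca-3,7-dien-10-yn-1-yl]oxirane F4.
  - Al(Oi-Pr)3 in hot toluene isomerises the epoxide to (6E,10E)-2,6,10-trimethylpentadeca-1,6,10-trien-13-yn-3-ol F5.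
  - SOCl2 in Et2O transposes F5 by an SNi' process, through a cyclic transition state with the chain pseudo-equatorial. This gives (2E,6E,10E)-1-chloro-2,6,10-trimethylpentadeca-2,6,10-trien-13-yne F6.
  - F6 takes the place of 5 in step 5.

**Step 6.**
- What may go wrong:
  - Hydride may be delivered to the wrong allyl terminus, which shifts the double bond.
  - The E geometry may erode through π–σ–π isomerisation of the allylpalladium species.
  - The alkyne may be partly reduced.
- Fallback: it sets out from 5, avoids sulfur altogether (steps 4 to 6) and comes back at 9.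
  - Commercial (2E,6E)-farnesyl chloride F7 is converted with activated barium (BaI2, lithium biphenylide, THF, −78 °C) into (2E,6E)-farnesylbarium chloride F8.
  - F8 is an allyl metal that keeps its geometry at −78 °C and couples with allylic bromides at its α-carbon.
  - Its reaction with 5 is a union of two allyl halides by polarity reversal and gives 9 directly.
  - It is not the first choice because the reagent is basic enough to threaten the CH2 between alkyne and olefin.

**Step 8.**
- What may go wrong:
  - A proton may be transferred from the doubly allylic CH2 to the alkenyllithium, with loss of nucleophile and conjugation of the diene.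
  - A second addition to the squarate may occur.
  - The tertiary, doubly allylic alcohol may ionise on silica.
- Fallback: it sets out from 9, replaces steps 7 and 8, and comes back at 14.
  - Titanium-catalysed hydromagnesiation (i-BuMgBr, Cp2TiCl2 5 mol %, Et2O, rt) is a syn addition to dialkylalkynes. It gives the less basic (E)-alkenylmagnesium bromide F9.
  - F9 is added to 12 at −78 to −20 °C and quenched with NH4Cl.
  - The modest regioselectivity of this hydrometalation does no harm, for the reason given under step 7.

## Further compounds

F1 | step 9 | chloro(2,3-dimethoxymaleoyl)bis(triphenylphosphine)cobalt(III) | COC1=C(OC)C(=O)[Co-2](Cl)([P+](c2ccccc2)(c2ccccc2)c2ccccc2)([P+](c2ccccc2)(c2ccccc2)c2ccccc2)C1=O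
F2 | step 9 | ubiquinone-6 | COC1=C(OC)C(=O)C(C/C=C(\C)CC/C=C(\C)CC/C=C(\C)CC/C=C(\C)CC/C=C(\C)CCC=C(C)C)=C(C)C1=O
F3 | step 2 | (6E,10E)-3-bromo-2,6,10-trimethylpentadeca-6,10-dien-13-yn-2-ol (racemic) | CC#CC/C=C(\C)CC/C=C(\C)CCC(Br)C(C)(C)O
F4 | step 2 | 2,2-dimethyl-3-[(3E,7E)-3,7-dimethyldodeca-3,7-dien-10-yn-1-yl]oxirane (racemic) | CC#CC/C=C(\C)CC/C=C(\C)CCC1OC1(C)C
F5 | step 2 | (6E,10E)-2,6,10-trimethylpentadeca-1,6,10-trien-13-yn-3-ol (racemic) | CC#CC/C=C(\C)CC/C=C(\C)CCC(O)C(C)=C
F6 | step 2 | (2E,6E,10E)-1-chloro-2,6,10-trimethylpentadeca-2,6,10-trien-13-yne | CC#CC/C=C(\C)CC/C=C(\C)CC/C=C(\C)CCl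
F7 | step 6 | (2E,6E)-farnesyl chloride | ClC/C=C(\C)CC/C=C(\C)CCC=C(C)C
F8 | step 6 | (2E,6E)-farnesylbarium chloride | Cl[Ba]C/C=C(\C)CC/C=C(\C)CCC=C(C)C
F9 | step 8 | (E)-alkenylmagnesium bromide from 9, Mg at C2 | C/C([Mg]Br)=C\C/C=C(\C)CC/C=C(\C)CC/C=C(\C)CC/C=C(\C)CC/C=C(\C)CCC=C(C)C
A1 | alternative 1 | 2,3-dimethoxy-5-methylhydroquinone | COc1c(O)cc(C)c(O)c1OC
A2 | alternative 1 | all-E-hexaprenol | OC/C=C(\C)CC/C=C(\C)CC/C=C(\C)CC/C=C(\C)CC/C=C(\C)CCC=C(C)C
A3 | alternative 2 | 2-(chloromethyl)-5,6-dimethoxy-3-methyl-1,4-benzoquinone | COC1=C(OC)C(=O)C(CCl)=C(C)C1=O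
A4 | alternative 2 | dimethyl[(1E,5E,9E,13E,17E)-2,6,10,14,18,22-hexamethyltricosa-1,5,9,13,17,21-hexaen-1-yl]alane | C[Al](C)/C=C(\C)CC/C=C(\C)CC/C=C(\C)CC/C=C(\C)CC/C=C(\C)CCC=C(C)C
A5 | alternative 2 | (5E,9E,13E,17E)-6,10,14,18,22-pentamethyltricosa-5,9,13,17,21-pentaen-1-yne | C#CCC/C=C(\C)CC/C=C(\C)CC/C=C(\C)CC/C=C(\C)CCC=C(C)C
A6 | alternative 3 | pentacarbonyl[(1,2-dimethoxyethenyl)(methoxy)carbene]chromium(0) | COC=C(OC)C(OC)=[Cr](=C=O)(=C=O)(=C=O)(=C=O)=C=O
A7 | alternative 3 | 2,3,4-trimethoxy-5-methyl-6-[(all-E)-hexaprenyl]phenol | COc1c(OC)c(OC)c(C)c(C/C=C(\C)CC/C=C(\C)CC/C=C(\C)CC/C=C(\C)CC/C=C(\C)CCC=C(C)C)c1O
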